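The dimer is cut at the butenolide (the C7=C11 olefin plus the C8–O acyl bond, made by intramolecular Horner–Wadsworth–Emmons olefination) and at C11–C13. This leaves two elemane cyclohexanes. These rings (C5–C10 and C5′–C10′) carry the same trans pair, quaternary C10 (methyl, vinyl) next to C5 (isopropenyl), but as mirror images: 5R,10R beside the butenolide and 5′S,10′S beside the saturated lactone. One [4+2] cycloaddition of a 2-silyloxybutadiene with an E-configured 2-methyl enal ester is run once with each antipode of a cationic oxazaborolidine. It forms C5–C6 and C9–C10, closes the ring, fixes both stereocentres and leaves a C7=C8 enol ether for lactone building.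

Key step: step 2

Remark (numbering): elemane numbering is used. Primed atoms belong to the saturated-lactone half. Series A is 5R,10R and series B is 5S,10S.
Remark (assumption): the (R)-prolinol-derived catalyst is taken to give the (1S,6S) adduct of series A. If the sense were reversed, the catalysts of steps 2 and 7 would simply change places.
Remark (structure analysis): in the butenolide, O8 is equatorial and trans to the C10 methyl. In the saturated lactone, O8′ is axial and cis to the C10′ methyl, and carbon (C11′) sits on C7′, where the cycloaddition places oxygen. Series B therefore needs a 1,2-shift of the oxygen (steps 11–16).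

Step 1
Reactants: 1 methyl vinyl ketone (but-3-en-2-one)
Product: 2 2-(tert-butyldimethylsilyloxy)buta-1,3-diene
Conditions: TBSOTf, Et3N, Et2O, 0 °C
Reagents that add atoms: tert-butyldimethylsilyl trifluoromethanesulfonate, CC(C)(C)[Si](C)(C)OS(=O)(=O)C(F)(F)F
Why: Soft enolisation at the only enolisable position (the methyl group) followed by O-silylation is a standard silyl enol ether formation and gives the 2-silyloxydiene.

Step 2
Reactants: 2 2-(tert-butyldimethylsilyloxy)buta-1,3-diene; 3 ethyl (E)-3-methyl-4-oxobut-2-enoate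
Product: 4 ethyl (1S,6S)-3-(tert-butyldimethylsilyloxy)-6-formyl-6-methylcyclohex-3-ene-1-carboxylate (series A; formyl on C10 trans to ester on C5)
Conditions: (R)-3,3-diphenyl-1-(2-methylphenyl)tetrahydro-1H,3H-pyrrolo[1,2-c][1,3,2]oxazaborole (20 mol %), HN(SO2CF3)2 (17 mol %), CH2Cl2, −78 °C
Reagents that add atoms: none
Why: The N-protonated oxazaborolidine binds the formyl oxygen of 3 at boron (formyl C–H···O contact, ester left free) and the diene adds in a concerted but asynchronous, suprafacial [4+2] cycloaddition, the closest known reaction type being the cationic-oxazaborolidine-catalysed Diels–Alder reaction of 2-substituted enals with 2-silyloxydienes. The six-membered ring C5–C10 is closed intermolecularly by the joint formation of C5–C6 and C9–C10. The relative configuration (formyl on C10 trans to ester on C5) is a direct copy of the E geometry of 3, because both bonds form on one face of the olefin. The absolute configuration of C5 and C10 is decided only by the catalyst, whose aryl groups screen one face of the bound s-trans enal, and endo or exo orientation is irrelevant because the diene termini are unsubstituted. The step needs regioselectivity: activation through the aldehyde makes the ester-bearing C5 the electrophilic end, which pairs with the nucleophilic CH2 next to the silyloxy carbon, so that oxygen ends on C7, para to C10. A slight excess of oxazaborolidine over acid and the low temperature protect the acid-labile enol ether.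

Step 3
Reactants: 4 ethyl (1S,6S)-3-(tert-butyldimethylsilyloxy)-6-formyl-6-methylcyclohex-3-ene-1-carboxylate
Product: 5 ethyl (1S,6R)-3-(tert-butyldimethylsilyloxy)-6-ethenyl-6-methylcyclohex-3-ene-1-carboxylate
Conditions: Ph3PCH3Br, KHMDS, THF, 0 °C; then 4, −78 → 0 °C
Reagents that add atoms: methyltriphenylphosphonium bromide, C[P+](c1ccccc1)(c1ccccc1)c1ccccc1.[Br-]
Why: Wittig methylenation: the small ylide attacks the non-enolisable formyl group much faster than the ester, and the basic, non-aqueous medium leaves the silyl enol ether and both stereocentres untouched.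

Step 4
Reactants: 5 ethyl (1S,6R)-3-(tert-butyldimethylsilyloxy)-6-ethenyl-6-methylcyclohex-3-ene-1-carboxylate
Product: 6 2-[(1S,6R)-3-(tert-butyldimethylsilyloxy)-6-ethenyl-6-methylcyclohex-3-en-1-yl]propan-2-ol
Conditions: MeMgBr (3.5 equiv), THF, 0 °C → rt; pH 7 buffer
Reagents that add atoms: methylmagnesium bromide, C[Mg]Br
Why: Double Grignard addition to the only remaining carbonyl group gives the dimethylcarbinol, the tert-butyldimethylsilyl enol ether being inert to the magnesium reagent and to a neutral quench.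

Step 5
Reactants: 6 2-[(1S,6R)-3-(tert-butyldimethylsilyloxy)-6-ethenyl-6-methylcyclohex-3-en-1-yl]propan-2-ol
Product: 7 tert-butyl{[(4R,5R)-4-ethenyl-4-methyl-5-(prop-1-en-2-yl)cyclohex-1-en-1-yl]oxy}dimethylsilane
Conditions: methyl N-(triethylammoniosulfonyl)carbamate (inner salt), toluene, 60 °C
Reagents that add atoms: none
Why: Dehydration through the sulfamate ester (syn-elimination under neutral conditions that spare the enol ether) should favour the isopropenyl group, because the methyl hydrogens are more numerous and more accessible than the single C5–H and the tetrasubstituted alternative would press against the quaternary C10.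

Step 6
Reactants: 7 tert-butyl{[(4R,5R)-4-ethenyl-4-methyl-5-(prop-1-en-2-yl)cyclohex-1-en-1-yl]oxy}dimethylsilane
Product: 9 (2R,4R,5R)-4-ethenyl-2-hydroxy-4-methyl-5-(prop-1-en-2-yl)cyclohexan-1-one, via alpha-silyloxy ketone 8 (not isolated)
Conditions: mCPBA (1.0 equiv), CH2Cl2, −20 °C; then HF·pyridine, THF, 0 °C
Reagents that add atoms: 3-chloroperoxybenzoic acid, OOC(=O)c1cccc(Cl)c1
Why: Rubottom oxidation: the peracid should pick the electron-rich C7=C8 enol ether over the vinyl and isopropenyl groups and approach anti to the pseudo-axial C10 methyl, so that after silyl migration and fluoride cleavage O8 sits equatorial (8R), which is also the more stable, epimerisable arrangement.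

Step 7
Reactants: 2 2-(tert-butyldimethylsilyloxy)buta-1,3-diene; 3 ethyl (E)-3-methyl-4-oxobut-2-enoate
Product: 10 ethyl (1R,6R)-3-(tert-butyldimethylsilyloxy)-6-formyl-6-methylcyclohex-3-ene-1-carboxylate (series B; antipode of 4)
Conditions: (S)-3,3-diphenyl-1-(2-methylphenyl)tetrahydro-1H,3H-pyrrolo[1,2-c][1,3,2]oxazaborole (20 mol %), HN(SO2CF3)2 (17 mol %), CH2Cl2, −78 °C
Reagents that add atoms: none
Why: This is the same catalytic Diels–Alder reaction under the mirror-image catalyst, with identical regiochemistry and trans relation but attack on the opposite enantioface, which sets C5′ and C10′.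

Step 8
Reactants: 10 ethyl (1R,6R)-3-(tert-butyldimethylsilyloxy)-6-formyl-6-methylcyclohex-3-ene-1-carboxylate
Product: 11 ethyl (1R,6S)-3-(tert-butyldimethylsilyloxy)-6-ethenyl-6-methylcyclohex-3-ene-1-carboxylate
Conditions: Ph3PCH3Br, KHMDS, THF, 0 °C; then 10, −78 → 0 °C
Reagents that add atoms: methyltriphenylphosphonium bromide, C[P+](c1ccccc1)(c1ccccc1)c1ccccc1.[Br-]
Why: Wittig methylenation of the non-enolisable aldehyde proceeds exactly as in step 3, with no stereocentre involved.

Step 9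
Reactants: 11 ethyl (1R,6S)-3-(tert-butyldimethylsilyloxy)-6-ethenyl-6-methylcyclohex-3-ene-1-carboxylate
Product: 12 2-[(1R,6S)-3-(tert-butyldimethylsilyloxy)-6-ethenyl-6-methylcyclohex-3-en-1-yl]propan-2-ol
Conditions: MeMgBr (3.5 equiv), THF, 0 °C → rt; pH 7 buffer
Reagents that add atoms: methylmagnesium bromide, C[Mg]Br
Why: Double Grignard addition to the ester proceeds as in step 4.

Step 10
Reactants: 12 2-[(1R,6S)-3-(tert-butyldimethylsilyloxy)-6-ethenyl-6-methylcyclohex-3-en-1-yl]propan-2-ol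
Product: 13 tert-butyl{[(4S,5S)-4-ethenyl-4-methyl-5-(prop-1-en-2-yl)cyclohex-1-en-1-yl]oxy}dimethylsilane
Conditions: methyl N-(triethylammoniosulfonyl)carbamate (inner salt), toluene, 60 °C
Reagents that add atoms: none
Why: Neutral sulfamate syn-elimination proceeds as in step 5, with the same steric and statistical bias towards the isopropenyl group.

Step 11
Reactants: 13 tert-butyl{[(4S,5S)-4-ethenyl-4-methyl-5-(prop-1-en-2-yl)cyclohex-1-en-1-yl]oxy}dimethylsilane
Product: 14 (2S,4S,5S)-2-(tert-butyldimethylsilyloxy)-4-ethenyl-4-methyl-5-(prop-1-en-2-yl)cyclohexan-1-one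
Conditions: mCPBA (1.0 equiv), CH2Cl2, −20 → 0 °C
Reagents that add atoms: 3-chloroperoxybenzoic acid, OOC(=O)c1cccc(Cl)c1
Why: Rubottom oxidation as in step 6 is stopped at the silyl-migrated alpha-silyloxy ketone, which puts the required oxygen on C8′ (its configuration is erased later) and keeps it protected for the olefination.

Step 12
Reactants: 14 (2S,4S,5S)-2-(tert-butyldimethylsilyloxy)-4-ethenyl-4-methyl-5-(prop-1-en-2-yl)cyclohexan-1-one; 15 triethyl phosphonoacetate
Product: 16 ethyl (2E)-2-[(2S,4S,5S)-2-(tert-butyldimethylsilyloxy)-4-ethenyl-4-methyl-5-(prop-1-en-2-yl)cyclohexylidene]acetate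
Conditions: 15, NaH, THF, 0 °C; then 14, rt → 50 °C
Reagents that add atoms: none
Why: Horner–Wadsworth–Emmons olefination turns the C7′ carbonyl carbon into the C7′–C11′ link, and the ester should settle anti to the bulky C8′ silyloxy group (E), which later keeps ester and hydroxyl apart.

Step 13
Reactants: 16 ethyl (2E)-2-[(2S,4S,5S)-2-(tert-butyldimethylsilyloxy)-4-ethenyl-4-methyl-5-(prop-1-en-2-yl)cyclohexylidene]acetate
Product: 17 ethyl (2E)-2-[(2S,4S,5S)-4-ethenyl-2-hydroxy-4-methyl-5-(prop-1-en-2-yl)cyclohexylidene]acetate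
Conditions: HF·pyridine, pyridine, THF, 0 °C → rt
Reagents that add atoms: none
Why: Fluoride-mediated silyl ether cleavage frees the allylic alcohol, and the E geometry prevents closure to a butenolide.

Step 14
Reactants: 17 ethyl (2E)-2-[(2S,4S,5S)-4-ethenyl-2-hydroxy-4-methyl-5-(prop-1-en-2-yl)cyclohexylidene]acetate
Product: 18 ethyl (2E)-2-[(4S,5S)-4-ethenyl-4-methyl-2-oxo-5-(prop-1-en-2-yl)cyclohexylidene]acetate
Conditions: DMP [1,1,1-triacetoxy-1,1-dihydro-1,2-benziodoxol-3(1H)-one], CH2Cl2, 0 °C → rt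
Reagents that add atoms: none
Why: Hypervalent-iodine oxidation of the allylic alcohol under mild conditions completes the 1,2-shift of the carbonyl group from C7′ to C8′ and gives a doubly activated olefin.

Step 15
Reactants: 18 ethyl (2E)-2-[(4S,5S)-4-ethenyl-4-methyl-2-oxo-5-(prop-1-en-2-yl)cyclohexylidene]acetate
Product: 19 ethyl 2-[(1R,4S,5S)-4-ethenyl-4-methyl-2-oxo-5-(prop-1-en-2-yl)cyclohexyl]acetate
Conditions: Zn dust, AcOH, rt; then DBU (10 mol %), CH2Cl2, rt
Reagents that add atoms: none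
Why: Dissolving-metal conjugate reduction of a 4-oxo-2-enoate touches only the doubly activated C7′=C11′ bond, and base equilibration through the C8′ enolate places the acetate side chain equatorial, which sets C7′ (R) under thermodynamic control.

Step 16
Reactants: 19 ethyl 2-[(1R,4S,5S)-4-ethenyl-4-methyl-2-oxo-5-(prop-1-en-2-yl)cyclohexyl]acetate
Product: 21 (3aR,5S,6S,7aR)-6-ethenyl-6-methyl-5-(prop-1-en-2-yl)hexahydro-1-benzofuran-2(3H)-one, via hydroxy ester 20 (not isolated)
Conditions: LiBH(s-Bu)3, THF, −78 °C → rt; aqueous work-up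
Reagents that add atoms: none
Why: Ketone reduction by a bulky trialkylborohydride can only follow the equatorial trajectory (the axial one is closed by the syn-axial C10′ methyl), which sets C8′ (R) as the axial alkoxide cis to the C7′ side chain, and this alkoxide lactonises on warming to the cis-fused lactone.

Step 17
Reactants: 21 (3aR,5S,6S,7aR)-6-ethenyl-6-methyl-5-(prop-1-en-2-yl)hexahydro-1-benzofuran-2(3H)-one
Product: 24 (3aR,5S,6S,7aR)-6-ethenyl-6-methyl-3-methylidene-5-(prop-1-en-2-yl)hexahydro-1-benzofuran-2(3H)-one, via Mannich base 22 (not isolated), via methiodide 23 (not isolated)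
Conditions: LDA, THF, −78 °C; CH2=NMe2 I, −78 °C → rt; MeI, MeOH, rt; aq NaHCO3, CH2Cl2
Reagents that add atoms: N,N-dimethylmethyleneiminium iodide, C=[N+](C)C.[I-]
Why: Mannich-type aminomethylation of the lactone enolate, quaternisation and Hofmann-type elimination is the standard alpha-methylenation of gamma-lactones and adds C13′.

Step 18
Reactants: 24 (3aR,5S,6S,7aR)-6-ethenyl-6-methyl-3-methylidene-5-(prop-1-en-2-yl)hexahydro-1-benzofuran-2(3H)-one
Product: 25 (3S,3aR,5S,6S,7aR)-6-ethenyl-6-methyl-3-[2-(phenylsulfanyl)ethyl]-5-(prop-1-en-2-yl)hexahydro-1-benzofuran-2(3H)-one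
Conditions: PhSMe, n-BuLi, DABCO, THF, 0 °C; CuI (0.5 equiv per Li), −40 °C; 24, −78 °C; AcOH, −78 °C
Reagents that add atoms: thioanisole, CSc1ccccc1
Why: Organocuprate conjugate addition joins C13 to C13′, and kinetic protonation of the resulting enolate from the convex face of the cis-fused bicycle (the face of H7′ and H8′) should set C11′ (S) with the chain on the concave face, as is general for Michael additions to cis-fused alpha-methylene lactones of this type.

Step 19
Reactants: 25 (3S,3aR,5S,6S,7aR)-6-ethenyl-6-methyl-3-[2-(phenylsulfanyl)ethyl]-5-(prop-1-en-2-yl)hexahydro-1-benzofuran-2(3H)-one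
Product: 27 (3S,3aR,5S,6S,7aR)-6-ethenyl-3-(2-iodoethyl)-6-methyl-5-(prop-1-en-2-yl)hexahydro-1-benzofuran-2(3H)-one, via sulfonium iodide 26 (not isolated)
Conditions: MeI (excess), NaI, DMF, 70 °C
Reagents that add atoms: methyl iodide, CI; sodium iodide, [Na+].[I-]
Why: S-Methylation gives a sulfonium salt in which iodide displaces thioanisole at the primary carbon (SN2), a neutral sulfide-to-iodide exchange that cannot epimerise C11′.

Step 20
Reactants: 27 (3S,3aR,5S,6S,7aR)-6-ethenyl-3-(2-iodoethyl)-6-methyl-5-(prop-1-en-2-yl)hexahydro-1-benzofuran-2(3H)-one; 28 allyl diethylphosphonoacetate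
Product: 29 prop-2-en-1-yl 2-(diethoxyphosphoryl)-4-[(3S,3aR,5S,6S,7aR)-6-ethenyl-6-methyl-2-oxo-5-(prop-1-en-2-yl)octahydro-1-benzofuran-3-yl]butanoate (both epimers at C11)
Conditions: 28 (2 equiv), NaH, THF–DMF, 0 °C; then 27, rt → 40 °C
Reagents that add atoms: none
Why: SN2 C-alkylation of the stabilised phosphonoacetate anion by a primary iodide forms C11–C13, the anion being far too weak a base to deprotonate the lactone and the new centre C11 being of no consequence because it becomes sp2.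

Step 21
Reactants: 29 prop-2-en-1-yl 2-(diethoxyphosphoryl)-4-[(3S,3aR,5S,6S,7aR)-6-ethenyl-6-methyl-2-oxo-5-(prop-1-en-2-yl)octahydro-1-benzofuran-3-yl]butanoate
Product: 30 2-(diethoxyphosphoryl)-4-[(3S,3aR,5S,6S,7aR)-6-ethenyl-6-methyl-2-oxo-5-(prop-1-en-2-yl)octahydro-1-benzofuran-3-yl]butanoic acid
Conditions: Pd(PPh3)4 (5 mol %), morpholine, THF, rt
Reagents that add atoms: none
Why: Tsuji–Trost-type deallylation: zerovalent palladium ionises only the allyl ester and morpholine traps the allyl fragment, so that lactone, phosphonate and the unactivated olefins stay intact.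

Step 22
Reactants: 30 2-(diethoxyphosphoryl)-4-[(3S,3aR,5S,6S,7aR)-6-ethenyl-6-methyl-2-oxo-5-(prop-1-en-2-yl)octahydro-1-benzofuran-3-yl]butanoic acid; 9 (2R,4R,5R)-4-ethenyl-2-hydroxy-4-methyl-5-(prop-1-en-2-yl)cyclohexan-1-one
Product: 31 (1R,4R,5R)-5-ethenyl-5-methyl-2-oxo-4-(prop-1-en-2-yl)cyclohexyl 2-(diethoxyphosphoryl)-4-[(3S,3aR,5S,6S,7aR)-6-ethenyl-6-methyl-2-oxo-5-(prop-1-en-2-yl)octahydro-1-benzofuran-3-yl]butanoate
Conditions: DCC, DMAP (cat.), CH2Cl2, 0 °C → rt
Reagents that add atoms: none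
Why: Steglich esterification joins the two antipodal halves through the C8–O bond with retention at C8, since only the acyl carbon reacts.

Step 23
Reactants: 31 (1R,4R,5R)-5-ethenyl-5-methyl-2-oxo-4-(prop-1-en-2-yl)cyclohexyl 2-(diethoxyphosphoryl)-4-[(3S,3aR,5S,6S,7aR)-6-ethenyl-6-methyl-2-oxo-5-(prop-1-en-2-yl)octahydro-1-benzofuran-3-yl]butanoate
Product: 32 (5R,6R,7aR)-6-ethenyl-3-{2-[(3S,3aR,5S,6S,7aR)-6-ethenyl-6-methyl-2-oxo-5-(prop-1-en-2-yl)octahydro-1-benzofuran-3-yl]ethyl}-6-methyl-5-(prop-1-en-2-yl)-5,6,7,7a-tetrahydro-1-benzofuran-2(4H)-one (CNP0332736.1)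
Conditions: LiCl, DBU, MeCN, rt, argon
Reagents that add atoms: none
Why: Intramolecular Horner–Wadsworth–Emmons olefination under soft-enolisation conditions closes the five-membered butenolide by forming C7=C11, the base being too weak to touch C11′ and C8 keeping its equatorial oxygen, the only arrangement that fits a planar butenolide on the chair with equatorial vinyl and isopropenyl groups.

Compound list
1 | methyl vinyl ketone | CC(=O)C=C | starting material
2 | 2-(tert-butyldimethylsilyloxy)buta-1,3-diene | C=CC(=C)O[Si](C)(C)C(C)(C)C | intermediate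
3 | ethyl (E)-3-methyl-4-oxobut-2-enoate | CCOC(=O)/C=C(\C)C=O | starting material
4 | ethyl (1S,6S)-3-(tert-butyldimethylsilyloxy)-6-formyl-6-methylcyclohex-3-ene-1-carboxylate | O=C[C@@]1(C)CC=C(O[Si](C)(C)C(C)(C)C)C[C@@H]1C(=O)OCC | intermediate
5 | ethyl (1S,6R)-3-(tert-butyldimethylsilyloxy)-6-ethenyl-6-methylcyclohex-3-ene-1-carboxylate | C=C[C@@]1(C)CC=C(O[Si](C)(C)C(C)(C)C)C[C@@H]1C(=O)OCC | intermediate
6 | 2-[(1S,6R)-3-(tert-butyldimethylsilyloxy)-6-ethenyl-6-methylcyclohex-3-en-1-yl]propan-2-ol | C=C[C@@]1(C)CC=C(O[Si](C)(C)C(C)(C)C)C[C@@H]1C(C)(C)O | intermediate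
7 | tert-butyl{[(4R,5R)-4-ethenyl-4-methyl-5-(prop-1-en-2-yl)cyclohex-1-en-1-yl]oxy}dimethylsilane | C=C[C@@]1(C)CC=C(O[Si](C)(C)C(C)(C)C)C[C@@H]1C(=C)C | intermediate
8 | (2R,4R,5R)-2-(tert-butyldimethylsilyloxy)-4-ethenyl-4-methyl-5-(prop-1-en-2-yl)cyclohexan-1-one | C=C[C@@]1(C)C[C@@H](O[Si](C)(C)C(C)(C)C)C(=O)C[C@@H]1C(=C)C | intermediate
9 | (2R,4R,5R)-4-ethenyl-2-hydroxy-4-methyl-5-(prop-1-en-2-yl)cyclohexan-1-one | C=C[C@@]1(C)C[C@@H](O)C(=O)C[C@@H]1C(=C)C | intermediate
10 | ethyl (1R,6R)-3-(tert-butyldimethylsilyloxy)-6-formyl-6-methylcyclohex-3-ene-1-carboxylate | O=C[C@]1(C)CC=C(O[Si](C)(C)C(C)(C)C)C[C@H]1C(=O)OCC | intermediate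
11 | ethyl (1R,6S)-3-(tert-butyldimethylsilyloxy)-6-ethenyl-6-methylcyclohex-3-ene-1-carboxylate | C=C[C@]1(C)CC=C(O[Si](C)(C)C(C)(C)C)C[C@H]1C(=O)OCC | intermediate
12 | 2-[(1R,6S)-3-(tert-butyldimethylsilyloxy)-6-ethenyl-6-methylcyclohex-3-en-1-yl]propan-2-ol | C=C[C@]1(C)CC=C(O[Si](C)(C)C(C)(C)C)C[C@H]1C(C)(C)O | intermediate
13 | tert-butyl{[(4S,5S)-4-ethenyl-4-methyl-5-(prop-1-en-2-yl)cyclohex-1-en-1-yl]oxy}dimethylsilane | C=C[C@]1(C)CC=C(O[Si](C)(C)C(C)(C)C)C[C@H]1C(=C)C | intermediate
14 | (2S,4S,5S)-2-(tert-butyldimethylsilyloxy)-4-ethenyl-4-methyl-5-(prop-1-en-2-yl)cyclohexan-1-one | C=C[C@]1(C)C[C@H](O[Si](C)(C)C(C)(C)C)C(=O)C[C@H]1C(=C)C | intermediate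
15 | triethyl phosphonoacetate | CCOC(=O)CP(=O)(OCC)OCC | starting material
16 | ethyl (2E)-2-[(2S,4S,5S)-2-(tert-butyldimethylsilyloxy)-4-ethenyl-4-methyl-5-(prop-1-en-2-yl)cyclohexylidene]acetate | C=C[C@]1(C)C[C@H](O[Si](C)(C)C(C)(C)C)/C(=C/C(=O)OCC)C[C@H]1C(=C)C | intermediate
17 | ethyl (2E)-2-[(2S,4S,5S)-4-ethenyl-2-hydroxy-4-methyl-5-(prop-1-en-2-yl)cyclohexylidene]acetate | C=C[C@]1(C)C[C@H](O)/C(=C/C(=O)OCC)C[C@H]1C(=C)C | intermediate
18 | ethyl (2E)-2-[(4S,5S)-4-ethenyl-4-methyl-2-oxo-5-(prop-1-en-2-yl)cyclohexylidene]acetate | C=C[C@]1(C)CC(=O)/C(=C/C(=O)OCC)C[C@H]1C(=C)C | intermediate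
19 | ethyl 2-[(1R,4S,5S)-4-ethenyl-4-methyl-2-oxo-5-(prop-1-en-2-yl)cyclohexyl]acetate | C=C[C@]1(C)CC(=O)[C@@H](CC(=O)OCC)C[C@H]1C(=C)C | intermediate
20 | ethyl 2-[(1R,2R,4S,5S)-4-ethenyl-2-hydroxy-4-methyl-5-(prop-1-en-2-yl)cyclohexyl]acetate (formed as its lithium alkoxide) | C=C[C@]1(C)C[C@@H](O)[C@@H](CC(=O)OCC)C[C@H]1C(=C)C | intermediate
21 | (3aR,5S,6S,7aR)-6-ethenyl-6-methyl-5-(prop-1-en-2-yl)hexahydro-1-benzofuran-2(3H)-one | C=C[C@]1(C)C[C@H]2OC(=O)C[C@H]2C[C@H]1C(=C)C | intermediate
22 | (3aR,5S,6S,7aR)-3-[(dimethylamino)methyl]-6-ethenyl-6-methyl-5-(prop-1-en-2-yl)hexahydro-1-benzofuran-2(3H)-one (C3 configuration irrelevant) | C=C[C@]1(C)C[C@H]2OC(=O)C(CN(C)C)[C@H]2C[C@H]1C(=C)C | intermediate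
23 | {[(3aR,5S,6S,7aR)-6-ethenyl-6-methyl-2-oxo-5-(prop-1-en-2-yl)octahydro-1-benzofuran-3-yl]methyl}trimethylammonium iodide | C=C[C@]1(C)C[C@H]2OC(=O)C(C[N+](C)(C)C)[C@H]2C[C@H]1C(=C)C.[I-] | intermediate
24 | (3aR,5S,6S,7aR)-6-ethenyl-6-methyl-3-methylidene-5-(prop-1-en-2-yl)hexahydro-1-benzofuran-2(3H)-one | C=C[C@]1(C)C[C@H]2OC(=O)C(=C)[C@H]2C[C@H]1C(=C)C | intermediate
25 | (3S,3aR,5S,6S,7aR)-6-ethenyl-6-methyl-3-[2-(phenylsulfanyl)ethyl]-5-(prop-1-en-2-yl)hexahydro-1-benzofuran-2(3H)-one | C=C[C@]1(C)C[C@H]2OC(=O)[C@@H](CCSc3ccccc3)[C@H]2C[C@H]1C(=C)C | intermediate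
26 | {2-[(3S,3aR,5S,6S,7aR)-6-ethenyl-6-methyl-2-oxo-5-(prop-1-en-2-yl)octahydro-1-benzofuran-3-yl]ethyl}(methyl)(phenyl)sulfonium iodide | C=C[C@]1(C)C[C@H]2OC(=O)[C@@H](CC[S+](C)c3ccccc3)[C@H]2C[C@H]1C(=C)C.[I-] | intermediate
27 | (3S,3aR,5S,6S,7aR)-6-ethenyl-3-(2-iodoethyl)-6-methyl-5-(prop-1-en-2-yl)hexahydro-1-benzofuran-2(3H)-one | C=C[C@]1(C)C[C@H]2OC(=O)[C@@H](CCI)[C@H]2C[C@H]1C(=C)C | intermediate
28 | allyl diethylphosphonoacetate | C=CCOC(=O)CP(=O)(OCC)OCC | starting material
29 | prop-2-en-1-yl 2-(diethoxyphosphoryl)-4-[(3S,3aR,5S,6S,7aR)-6-ethenyl-6-methyl-2-oxo-5-(prop-1-en-2-yl)octahydro-1-benzofuran-3-yl]butanoate | C=C[C@]1(C)C[C@H]2OC(=O)[C@@H](CCC(C(=O)OCC=C)P(=O)(OCC)OCC)[C@H]2C[C@H]1C(=C)C | intermediate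
30 | 2-(diethoxyphosphoryl)-4-[(3S,3aR,5S,6S,7aR)-6-ethenyl-6-methyl-2-oxo-5-(prop-1-en-2-yl)octahydro-1-benzofuran-3-yl]butanoic acid | C=C[C@]1(C)C[C@H]2OC(=O)[C@@H](CCC(C(=O)O)P(=O)(OCC)OCC)[C@H]2C[C@H]1C(=C)C | intermediate
31 | (1R,4R,5R)-5-ethenyl-5-methyl-2-oxo-4-(prop-1-en-2-yl)cyclohexyl 2-(diethoxyphosphoryl)-4-[(3S,3aR,5S,6S,7aR)-6-ethenyl-6-methyl-2-oxo-5-(prop-1-en-2-yl)octahydro-1-benzofuran-3-yl]butanoate | C=C[C@@]1(C)C[C@@H](OC(=O)C(CC[C@@H]2C(=O)O[C@@H]3C[C@@](C)(C=C)[C@H](C(=C)C)C[C@H]23)P(=O)(OCC)OCC)C(=O)C[C@@H]1C(=C)C | intermediate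
32 | CNP0332736.1, (5R,6R,7aR)-6-ethenyl-3-{2-[(3S,3aR,5S,6S,7aR)-6-ethenyl-6-methyl-2-oxo-5-(prop-1-en-2-yl)octahydro-1-benzofuran-3-yl]ethyl}-6-methyl-5-(prop-1-en-2-yl)-5,6,7,7a-tetrahydro-1-benzofuran-2(4H)-one | C=C[C@@]1(C)C[C@H]2OC(=O)C(CC[C@@H]3C(=O)O[C@@H]4C[C@@](C)(C=C)[C@H](C(=C)C)C[C@H]34)=C2C[C@@H]1C(=C)C | target

Total step count: 23 (steps 2 and 7 are the two runs of the key step).
Longest linear sequence: 18 steps (step 1, then steps 7–23).

Steps most likely to fail

**Step 2 (and its mirror run, step 7).**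
- What may go wrong: facial or regiochemical control may erode, or the diene may undergo protodesilylation and open-chain Mukaiyama-type addition under the cationic catalyst.
- Fallback idea: chirality is taken from a resolution that uses both antipodes instead of from the catalyst.
- Setting out from 2 and 3, the cycloaddition is run with an achiral Lewis acid (AlMe2Cl, CH2Cl2, −78 °C).
- The racemate (4 plus 10) is carried through the chemistry of steps 3–6. This gives racemic hydroxyketone, that is 9 together with its antipode (2S,4S,5S)-4-ethenyl-2-hydroxy-4-methyl-5-(prop-1-en-2-yl)cyclohexan-1-one F1.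
- The mixture is split by enzymatic acylation (Candida antarctica lipase B, vinyl acetate, tert-butyl methyl ether). This is drawn here for acylation of the series B antipode to (1S,4S,5S)-5-ethenyl-5-methyl-2-oxo-4-(prop-1-en-2-yl)cyclohexyl acetate F2.
- Unreacted 9 comes back to the route at step 22.
- F2 is methanolysed (K2CO3, MeOH) to F1, which is silylated (TBSCl, imidazole, DMF) and comes back to the route at 14.

**Step 12.**
- What may go wrong: the hindered alpha-silyloxy ketone may be enolised, with silyl migration between the two oxygens, or olefination may be slow or of poor geometric selectivity.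
- Fallback idea: addition followed by rearrangement replaces the phosphonate olefination.
- Setting out from 14, the small nucleophile lithium ethoxyacetylide (ethoxyacetylene, n-BuLi, THF, −78 °C) should add to the ketone to give (2S,4S,5S)-2-(tert-butyldimethylsilyloxy)-4-ethenyl-1-(ethoxyethynyl)-4-methyl-5-(prop-1-en-2-yl)cyclohexan-1-ol F3.
- Meyer–Schuster rearrangement of F3 (AuCl3, 5 mol %, EtOH, CH2Cl2, rt) should give the unsaturated ethyl ester and comes back to the route at 16.

**Step 20.**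
- What may go wrong: proton transfer from C11′ may be followed by three-membered ring closure or epimerisation, hydrogen iodide may be lost, or a second alkylation may occur.
- Fallback idea: the central bond C13′–C13 is made by a radical addition without base, which bypasses 25–27.
- Setting out from 24, conjugate addition of benzeneselenol ((PhSe)2, NaBH4, EtOH, then AcOH), with the same convex-face protonation, should give (3S,3aR,5S,6S,7aR)-6-ethenyl-6-methyl-3-[(phenylselanyl)methyl]-5-(prop-1-en-2-yl)hexahydro-1-benzofuran-2(3H)-one F4.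
- In parallel, 28 is condensed with paraformaldehyde (Knoevenagel condensation, piperidine, AcOH, toluene, reflux, water separator) to prop-2-en-1-yl 2-(diethoxyphosphoryl)prop-2-enoate F5.
- A Giese reaction of F4 with excess F5 (Bu3SnH added slowly, AIBN, benzene, 80 °C) comes back to the route at 29.

Further compounds
F1 | step 2 | (2S,4S,5S)-4-ethenyl-2-hydroxy-4-methyl-5-(prop-1-en-2-yl)cyclohexan-1-one | C=C[C@]1(C)C[C@H](O)C(=O)C[C@H]1C(=C)C
F2 | step 2 | (1S,4S,5S)-5-ethenyl-5-methyl-2-oxo-4-(prop-1-en-2-yl)cyclohexyl acetate | C=C[C@]1(C)C[C@H](OC(C)=O)C(=O)C[C@H]1C(=C)C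
F3 | step 12 | (2S,4S,5S)-2-(tert-butyldimethylsilyloxy)-4-ethenyl-1-(ethoxyethynyl)-4-methyl-5-(prop-1-en-2-yl)cyclohexan-1-ol | C=C[C@]1(C)C[C@H](O[Si](C)(C)C(C)(C)C)C(O)(C#COCC)C[C@H]1C(=C)C
F4 | step 20 | (3S,3aR,5S,6S,7aR)-6-ethenyl-6-methyl-3-[(phenylselanyl)methyl]-5-(prop-1-en-2-yl)hexahydro-1-benzofuran-2(3H)-one | C=C[C@]1(C)C[C@H]2OC(=O)[C@@H](C[Se]c3ccccc3)[C@H]2C[C@H]1C(=C)C
F5 | step 20 | prop-2-en-1-yl 2-(diethoxyphosphoryl)prop-2-enoate | C=CCOC(=O)C(=C)P(=O)(OCC)OCC
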